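**Plan**

- Retrosynthetic cuts: the oxirane C–O bonds at C12/C13 and the two O–Si bonds come off last. The O15–C1 lactone bond is then exchanged for an O17–C1 bond by reversing a [3,3] acyloxy shift over C15–C16–C17 (16- to 18-membered lactone). The remaining cuts are O17–C1, C11–C12, C6–C7, C16–C17, C14–C15 and C2–C3.
- Enabling feature: the lactone oxygen on C15 is allylic to the C16–C17 alkene, which is conjugated with the thiazole ring. The C1 acyloxy group can therefore first be placed on C17 and then moved to C15 across the C15–C16–C17 allyl unit. Thiazole N3 lies four atoms from C16 and can hold palladium on C16.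
- Forward order: iodo dienol 10 (C12–C17), aldehyde 15 (C7–C11) and ketone 24 (C1–C6) are made separately. They are joined by aldol (C6–C7) and B-alkyl Suzuki coupling (C11–C12). Macrolactonisation at O17 closes the 18-membered ring, the shift contracts it to the 16-membered lactone, and desilylation and formation of the oxirane ring follow.
- Stereochemistry: C4 comes from the (R)-Roche ester, C3 from a chelation-controlled Mukaiyama aldol, C8 from an Evans alkylation, and C6/C7 from a matched chlorotitanium enolate aldol. C17 is set by a ligand-controlled alkenylzinc addition and is transferred to C15 in the shift. C12/C13 come from face-selective epoxidation of the macrocycle. The 12Z, 15E and 16E geometries come from hydroalumination–iodination, syn-hydrozirconation and the chair of the shift.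

Key step: step 21

Remark: locants C1–C17 in the comments follow the seco-acid chain (C1 = lactone carbonyl, C17 = thiazolyl carbinol); the target is taken as drawn, with one methyl group on C4 (4S).
Abbreviations: TBS = tert-butyldimethylsilyl, TES = triethylsilyl, TMS = trimethylsilyl, MIB = (2S)-3-exo-morpholinoisoborneol, 9-BBN = 9-borabicyclo[3.3.1]nonane.

**Route**

Step 1
Reactants: 1 but-2-yn-1-ol
Product: 3 (2Z)-3-iodobut-2-en-1-ol, via cyclic alkenylalanate 2 (not isolated)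
Conditions: NaAlH2(OCH2CH2OMe)2 (Red-Al), Et2O, 0 → 23 °C; then I2, THF, −78 → 0 °C
Reagents that add atoms: iodine, II
Why: Hydroxyl-directed trans-hydroalumination of the propargylic alcohol puts aluminium on C3 inside a five-membered alanate, and iodinolysis of the C–Al bond with retention gives the (Z)-iodoalkene that becomes the C12–C13 alkene (hydroalumination–iodination).

Step 2
Reactants: 3 (2Z)-3-iodobut-2-en-1-ol
Product: 4 (2Z)-1-bromo-3-iodobut-2-ene
Conditions: CBr4, PPh3, CH2Cl2, 0 °C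
Reagents that add atoms: tetrabromomethane, BrC(Br)(Br)Br
Why: Appel bromination displaces the oxyphosphonium group at the primary allylic carbon by SN2 and leaves the alkene geometry untouched.

Step 3
Reactants: 4 (2Z)-1-bromo-3-iodobut-2-ene; 5 prop-1-yn-1-ylmagnesium bromide
Product: 6 (5Z)-6-iodohept-5-en-2-yne
Conditions: CuBr·SMe2 (5 mol%), THF, −20 → 23 °C
Reagents that add atoms: none
Why: Copper-catalysed coupling of an alkynyl Grignard reagent with a primary allylic bromide should give the skipped enyne by direct substitution, because the γ-carbon is fully substituted and the vinyl iodide is inert at this temperature.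

Step 4
Reactants: 6 (5Z)-6-iodohept-5-en-2-yne; 7 2-methyl-1,3-thiazole-4-carbaldehyde
Product: 10 (1S,2E,5Z)-6-iodo-2-methyl-1-(2-methyl-1,3-thiazol-4-yl)hepta-2,5-dien-1-ol, via alkenylzirconocene chloride 8 (not isolated), via alkenyl(methyl)zinc 9 (not isolated)
Conditions: Cp2Zr(H)Cl (1.3 equiv), CH2Cl2, 23 °C; solvent switch to toluene, Me2Zn, −65 °C; (−)-MIB (10 mol%), then 7, −30 → 0 °C
Reagents that add atoms: none
Why: syn-Hydrozirconation of the 2-alkyne puts zirconium on the less hindered, methyl-bearing carbon and fixes the 15E geometry, zirconium-to-zinc transmetalation gives the alkenylzinc, and its amino-alcohol-catalysed addition to the aldehyde (asymmetric alkenylzinc addition) should set C17 as (S) by Si-face attack, the sense this ligand shows with aryl aldehydes.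

Step 5
Reactants: 11 (4R)-4-benzyl-3-propanoyl-1,3-oxazolidin-2-one
Product: 13 (4R)-4-benzyl-3-[(2S)-2-methylpent-4-enoyl]-1,3-oxazolidin-2-one, via sodium enolate 12 (not isolated)
Conditions: NaN(SiMe3)2, THF, −78 °C; allyl iodide, −78 → −40 °C
Reagents that add atoms: allyl iodide, C=CCI
Why: Evans alkylation: the chelated sodium (Z)-enolate is alkylated on the face opposite the benzyl group of the (R)-auxiliary, which sets the later C8 centre as (S).

Step 6
Reactants: 13 (4R)-4-benzyl-3-[(2S)-2-methylpent-4-enoyl]-1,3-oxazolidin-2-one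
Product: 14 (2S)-2-methylpent-4-en-1-ol
Conditions: LiBH4, H2O (1 equiv), Et2O, 0 °C
Reagents that add atoms: none
Why: Reductive cleavage of the N-acyloxazolidinone by borohydride attack on the exocyclic carbonyl releases the primary alcohol without touching the α-stereocentre or the alkene.

Step 7
Reactants: 14 (2S)-2-methylpent-4-en-1-ol
Product: 15 (2S)-2-methylpent-4-enal
Conditions: Dess–Martin periodinane, CH2Cl2, 0 → 23 °C; used at once as a solution
Reagents that add atoms: none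
Why: Dess–Martin oxidation gives the α-chiral aldehyde under base-free conditions, so the stereocentre should not epimerise.

Step 8
Reactants: 16 methyl (2R)-3-hydroxy-2-methylpropanoate
Product: 17 methyl (2R)-3-(benzyloxy)-2-methylpropanoate
Conditions: benzyl 2,2,2-trichloroacetimidate, TfOH (cat.), CH2Cl2/cyclohexane, 23 °C
Reagents that add atoms: benzyl 2,2,2-trichloroacetimidate, N=C(OCc1ccccc1)C(Cl)(Cl)Cl
Why: Acid-catalysed benzylation with the trichloroacetimidate protects the hydroxyl without base, so the α-stereocentre of the ester (later C4) is not at risk.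

Step 9
Reactants: 17 methyl (2R)-3-(benzyloxy)-2-methylpropanoate
Product: 18 (2R)-3-(benzyloxy)-2-methylpropanal
Conditions: i-Bu2AlH, CH2Cl2, −78 °C; Rochelle salt work-up
Reagents that add atoms: none
Why: Partial reduction of the methyl ester stops at the aldehyde because the tetrahedral aluminium intermediate, chelated by the β-benzyloxy group, survives at −78 °C until work-up.

Step 10
Reactants: 18 (2R)-3-(benzyloxy)-2-methylpropanal
Product: 19 tert-butyl (3S,4R)-5-(benzyloxy)-3-hydroxy-4-methylpentanoate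
Conditions: 1-tert-butoxy-1-(trimethylsilyloxy)ethene, MgBr2·OEt2, CH2Cl2, −78 → −20 °C; 1 M HCl work-up
Reagents that add atoms: 1-tert-butoxy-1-(trimethylsilyloxy)ethene, C=C(OC(C)(C)C)O[Si](C)(C)C
Why: Chelation-controlled Mukaiyama aldol: magnesium bridges the aldehyde and benzyloxy oxygens in a six-membered chelate and the silyl ketene acetal adds anti to the C4 methyl group, which should give the 3,4-anti (3S) carbinol.

Step 11
Reactants: 19 tert-butyl (3S,4R)-5-(benzyloxy)-3-hydroxy-4-methylpentanoate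
Product: 20 tert-butyl (3S,4R)-5-(benzyloxy)-3-(TBS-oxy)-4-methylpentanoate
Conditions: TBSOTf, 2,6-lutidine, CH2Cl2, −78 °C
Reagents that add atoms: tert-butyldimethylsilyl trifluoromethanesulfonate, CC(C)(C)[Si](C)(C)OS(=O)(=O)C(F)(F)F
Why: Silyl triflate silylation of the secondary alcohol is fast at low temperature, where the tert-butyl ester is not attacked.

Step 12
Reactants: 20 tert-butyl (3S,4R)-5-(benzyloxy)-3-(TBS-oxy)-4-methylpentanoate
Product: 21 tert-butyl (3S,4R)-3-(TBS-oxy)-5-hydroxy-4-methylpentanoate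
Conditions: H2 (1 atm), Pd/C (palladium on carbon), EtOAc, 23 °C
Reagents that add atoms: none
Why: Hydrogenolysis of the benzyl ether in a neutral aprotic solvent leaves the silyl ether and the tert-butyl ester in place; no alkene or sulfur is present at this stage.

Step 13
Reactants: 21 tert-butyl (3S,4R)-3-(TBS-oxy)-5-hydroxy-4-methylpentanoate
Product: 22 tert-butyl (3S,4S)-3-(TBS-oxy)-4-methyl-5-oxopentanoate
Conditions: Dess–Martin periodinane, CH2Cl2, 0 → 23 °C
Reagents that add atoms: none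
Why: Dess–Martin oxidation gives the β-silyloxy α-methyl aldehyde under conditions that avoid epimerisation at C4 and elimination of the silyloxy group.

Step 14
Reactants: 22 tert-butyl (3S,4S)-3-(TBS-oxy)-4-methyl-5-oxopentanoate
Product: 23 tert-butyl (3S,4R,5RS)-3-(TBS-oxy)-5-hydroxy-4-methylheptanoate
Conditions: EtMgBr, Et2O, −78 °C
Reagents that add atoms: ethylmagnesium bromide, CC[Mg]Br
Why: Grignard addition to the aldehyde is much faster than attack on the hindered tert-butyl ester, and the configuration of the new carbinol does not matter because it is oxidised next.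

Step 15
Reactants: 23 tert-butyl (3S,4R,5RS)-3-(TBS-oxy)-5-hydroxy-4-methylheptanoate
Product: 24 tert-butyl (3S,4S)-3-(TBS-oxy)-4-methyl-5-oxoheptanoate
Conditions: Dess–Martin periodinane, CH2Cl2, 23 °C
Reagents that add atoms: none
Why: Dess–Martin oxidation of the secondary alcohol gives the ethyl ketone without base, so C4 keeps its configuration.

Step 16
Reactants: 24 tert-butyl (3S,4S)-3-(TBS-oxy)-4-methyl-5-oxoheptanoate; 15 (2S)-2-methylpent-4-enal
Product: 26 tert-butyl (3S,4S,6R,7S,8S)-3-(TBS-oxy)-7-hydroxy-4,6,8-trimethyl-5-oxoundec-10-enoate, via chlorotitanium enolate 25 (not isolated)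
Conditions: TiCl4, i-Pr2NEt, CH2Cl2, −78 °C; then 15, −78 → −50 °C
Reagents that add atoms: none
Why: Soft enolisation on the less hindered ethyl side gives the chlorotitanium (Z)-enolate, whose chair aldol transition state gives the 6,7-syn adduct; the C4 methyl stereocentre steers the enolate face to the 4,6-syn product and the (Z)-enolate prefers the anti-Felkin face of the α-methyl aldehyde (7,8-anti), so the two controls reinforce each other (matched chlorotitanium enolate aldol).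

Step 17
Reactants: 26 tert-butyl (3S,4S,6R,7S,8S)-3-(TBS-oxy)-7-hydroxy-4,6,8-trimethyl-5-oxoundec-10-enoate
Product: 27 tert-butyl (3S,4S,6R,7S,8S)-3,7-bis(TBS-oxy)-4,6,8-trimethyl-5-oxoundec-10-enoate
Conditions: TBSOTf, 2,6-lutidine, CH2Cl2, −78 → −20 °C
Reagents that add atoms: tert-butyldimethylsilyl trifluoromethanesulfonate, CC(C)(C)[Si](C)(C)OS(=O)(=O)C(F)(F)F
Why: Silyl triflate silylation protects the hindered C7 hydroxyl at a temperature where the ketone is not enolised and the tert-butyl ester is not cleaved.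

Step 18
Reactants: 27 tert-butyl (3S,4S,6R,7S,8S)-3,7-bis(TBS-oxy)-4,6,8-trimethyl-5-oxoundec-10-enoate; 10 (1S,2E,5Z)-6-iodo-2-methyl-1-(2-methyl-1,3-thiazol-4-yl)hepta-2,5-dien-1-ol
Product: 29 tert-butyl (3S,4S,6R,7S,8S,12Z,15E,17S)-3,7-bis(TBS-oxy)-17-hydroxy-4,6,8,12,16-pentamethyl-17-(2-methyl-1,3-thiazol-4-yl)-5-oxoheptadeca-12,15-dienoate, via B-alkyl-9-BBN borane 28 (not isolated)
Conditions: 9-BBN, THF, 23 °C; then 10, PdCl2(dppf) (10 mol%), AsPh3, Cs2CO3, DMF/H2O, 23 °C
Reagents that add atoms: none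
Why: 9-BBN hydroborates only the terminal alkene (the hindered ketone reacts far more slowly) and the B-alkyl Suzuki–Miyaura coupling joins C11 to C12 with retention of the (Z)-iodoalkene geometry while tolerating the free allylic alcohol.

Step 19
Reactants: 29 tert-butyl (3S,4S,6R,7S,8S,12Z,15E,17S)-3,7-bis(TBS-oxy)-17-hydroxy-4,6,8,12,16-pentamethyl-17-(2-methyl-1,3-thiazol-4-yl)-5-oxoheptadeca-12,15-dienoate
Product: 31 (3S,4S,6R,7S,8S,12Z,15E,17S)-3,7-bis(TBS-oxy)-17-hydroxy-4,6,8,12,16-pentamethyl-17-(2-methyl-1,3-thiazol-4-yl)-5-oxoheptadeca-12,15-dienoic acid, via bis(trimethylsilyl) derivative 30 (not isolated)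
Conditions: TMSOTf, 2,6-lutidine, CH2Cl2, 0 °C; then MeOH, aqueous citric acid, 0 °C
Reagents that add atoms: none
Why: The silyl triflate converts the tert-butyl ester into the silyl ester with loss of isobutene and silylates the C17 hydroxyl, and mild methanolysis then removes both trimethylsilyl groups while the two TBS ethers stay (silyl-triflate cleavage of a tert-butyl ester).

Step 20
Reactants: 31 (3S,4S,6R,7S,8S,12Z,15E,17S)-3,7-bis(TBS-oxy)-17-hydroxy-4,6,8,12,16-pentamethyl-17-(2-methyl-1,3-thiazol-4-yl)-5-oxoheptadeca-12,15-dienoic acid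
Product: 33 (4S,5S,7R,8S,9S,13Z,16E,18S)-4,8-bis(TBS-oxy)-5,7,9,13,17-pentamethyl-18-(2-methyl-1,3-thiazol-4-yl)-1-oxacyclooctadeca-13,16-diene-2,6-dione, via mixed anhydride 32 (not isolated)
Conditions: 2,4,6-trichlorobenzoyl chloride, Et3N, THF, 23 °C; then slow addition to DMAP, toluene, 60 °C (0.002 M)
Reagents that add atoms: none
Why: Yamaguchi macrolactonisation: DMAP attacks the less hindered carbonyl of the mixed anhydride and the acylpyridinium is captured by the C17 hydroxyl at high dilution, closing the 18-membered ring with retention at C17.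

Step 21
Reactants: 33 (4S,5S,7R,8S,9S,13Z,16E,18S)-4,8-bis(TBS-oxy)-5,7,9,13,17-pentamethyl-18-(2-methyl-1,3-thiazol-4-yl)-1-oxacyclooctadeca-13,16-diene-2,6-dione
Product: 34 (4S,5S,7R,8S,9S,13Z,16S)-4,8-bis(TBS-oxy)-5,7,9,13-tetramethyl-16-[(1E)-1-(2-methyl-1,3-thiazol-4-yl)prop-1-en-2-yl]-1-oxacyclohexadec-13-ene-2,6-dione
Conditions: PdCl2(MeCN)2 (20 mol%), THF, 23 → 40 °C, dark
Reagents that add atoms: none
Why: Proposed new method: divalent palladium is expected to bind the thiazole nitrogen and the C15–C16 alkene as a chelate, the lactone carbonyl oxygen then adds to C15 anti to palladium to give a 1,3-dioxan-2-ylium ion fused to a five-membered N–Pd–C16 palladacycle, and anti cleavage of the C17–O bond releases the thiazole-conjugated C16–C17 alkene, a net suprafacial [3,3] acyloxy shift. The closest known reactions are the [3,3] rearrangement of allylic acetates catalysed by divalent palladium (cyclisation-induced rearrangement) and the chelate-directed nucleopalladation of homoallylic amines, which places the nucleophile on the distal alkene carbon. The 16-membered lactone is closed by 6-endo attack of the ring carbonyl oxygen on C15 inside the 18-membered ring followed by loss of the O–C17 bond, that is by ring contraction and not by end-to-end cyclisation, so no high dilution is needed. C15 is set by 1,3-chirality transfer from C17 through the chair-like dioxanylium with the thiazole equatorial (the only chair in which nitrogen can reach palladium on C16), so (17S,15E) should give (15S,16E). The step needs oxygen attack at C15 and not at the methyl-bearing C16, which the five-membered chelate secures against the usual Markovnikov preference, and it must avoid ionisation to the allyl cation (loss of configuration and of the doubly allylic C14 proton), which the neutral, acid-free conditions secure. Conjugation of the new alkene with the thiazole should place the equilibrium on the side of 34.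

Step 22
Reactants: 34 (4S,5S,7R,8S,9S,13Z,16S)-4,8-bis(TBS-oxy)-5,7,9,13-tetramethyl-16-[(1E)-1-(2-methyl-1,3-thiazol-4-yl)prop-1-en-2-yl]-1-oxacyclohexadec-13-ene-2,6-dione
Product: 35 (4S,5S,7R,8S,9S,13Z,16S)-4,8-dihydroxy-5,7,9,13-tetramethyl-16-[(1E)-1-(2-methyl-1,3-thiazol-4-yl)prop-1-en-2-yl]-1-oxacyclohexadec-13-ene-2,6-dione
Conditions: HF·pyridine, pyridine, THF, 0 → 23 °C
Reagents that add atoms: none
Why: Buffered fluoride desilylation cleaves both secondary silyl ethers without ionising the allylic lactone or dehydrating the β-hydroxy ketone.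

Step 23
Reactants: 35 (4S,5S,7R,8S,9S,13Z,16S)-4,8-dihydroxy-5,7,9,13-tetramethyl-16-[(1E)-1-(2-methyl-1,3-thiazol-4-yl)prop-1-en-2-yl]-1-oxacyclohexadec-13-ene-2,6-dione
Product: 36 (1S,3S,7S,8S,10R,11S,12S,16R)-7,11-dihydroxy-8,10,12,16-tetramethyl-3-[(1E)-1-(2-methyl-1,3-thiazol-4-yl)prop-1-en-2-yl]-4,17-dioxabicyclo[14.1.0]heptadecane-5,9-dione
Conditions: dimethyldioxirane, CH2Cl2, −78 → −50 °C
Reagents that add atoms: dimethyldioxirane, CC1(C)OO1
Why: The electrophilic dioxirane epoxidises the electron-rich, non-conjugated C12–C13 alkene in preference to the thiazole-conjugated C16–C17 alkene and should approach from the outer face of the macrocycle, which leads to the (12R,13S)-oxirane (dioxirane epoxidation under macrocyclic stereocontrol).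

**Compound list**

1 | but-2-yn-1-ol | CC#CCO | starting material
2 | sodium 2,2-bis(2-methoxyethoxy)-3-methyl-2,5-dihydro-1,2-oxaluminol-2-uide (cyclic alkenylalanate, formed in the flask) | CC1=CCO[Al-]1(OCCOC)OCCOC.[Na+] | intermediate
3 | (2Z)-3-iodobut-2-en-1-ol | C/C(I)=C/CO | intermediate
4 | (2Z)-1-bromo-3-iodobut-2-ene | C/C(I)=C/CBr | intermediate
5 | prop-1-yn-1-ylmagnesium bromide (THF solution) | CC#C[Mg]Br | starting material
6 | (5Z)-6-iodohept-5-en-2-yne | CC#CC/C=C(/C)I | intermediate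
7 | 2-methyl-1,3-thiazole-4-carbaldehyde | Cc1nc(C=O)cs1 | starting material
8 | chlorobis(cyclopentadienyl)[(2E,5Z)-6-iodohepta-2,5-dien-2-yl]zirconium (formed in the flask) | C/C(=C\C/C=C(/C)I)[Zr](Cl)(C1C=CC=C1)C1C=CC=C1 | intermediate
9 | [(2E,5Z)-6-iodohepta-2,5-dien-2-yl](methyl)zinc (formed in the flask) | C/C(=C\C/C=C(/C)I)[Zn]C | intermediate
10 | (1S,2E,5Z)-6-iodo-2-methyl-1-(2-methyl-1,3-thiazol-4-yl)hepta-2,5-dien-1-ol | Cc1nc(cs1)[C@@H](O)/C(C)=C/C/C=C(/C)I | intermediate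
11 | (4R)-4-benzyl-3-propanoyl-1,3-oxazolidin-2-one | CCC(=O)N1[C@H](Cc2ccccc2)COC1=O | starting material
12 | sodium (Z)-enolate of 11 (formed in the flask) | C/C=C(\[O-])N1[C@H](Cc2ccccc2)COC1=O.[Na+] | intermediate
13 | (4R)-4-benzyl-3-[(2S)-2-methylpent-4-enoyl]-1,3-oxazolidin-2-one | C=CC[C@H](C)C(=O)N1[C@H](Cc2ccccc2)COC1=O | intermediate
14 | (2S)-2-methylpent-4-en-1-ol | C=CC[C@H](C)CO | intermediate
15 | (2S)-2-methylpent-4-enal | C=CC[C@H](C)C=O | intermediate
16 | methyl (2R)-3-hydroxy-2-methylpropanoate | OC[C@@H](C)C(=O)OC | starting material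
17 | methyl (2R)-3-(benzyloxy)-2-methylpropanoate | c1ccccc1COC[C@@H](C)C(=O)OC | intermediate
18 | (2R)-3-(benzyloxy)-2-methylpropanal | c1ccccc1COC[C@@H](C)C=O | intermediate
19 | tert-butyl (3S,4R)-5-(benzyloxy)-3-hydroxy-4-methylpentanoate | c1ccccc1COC[C@@H](C)[C@@H](O)CC(=O)OC(C)(C)C | intermediate
20 | tert-butyl (3S,4R)-5-(benzyloxy)-3-(TBS-oxy)-4-methylpentanoate | c1ccccc1COC[C@@H](C)[C@@H](O[Si](C)(C)C(C)(C)C)CC(=O)OC(C)(C)C | intermediate
21 | tert-butyl (3S,4R)-3-(TBS-oxy)-5-hydroxy-4-methylpentanoate | OC[C@@H](C)[C@@H](O[Si](C)(C)C(C)(C)C)CC(=O)OC(C)(C)C | intermediate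
22 | tert-butyl (3S,4S)-3-(TBS-oxy)-4-methyl-5-oxopentanoate | O=C[C@@H](C)[C@@H](O[Si](C)(C)C(C)(C)C)CC(=O)OC(C)(C)C | intermediate
23 | tert-butyl (3S,4R,5RS)-3-(TBS-oxy)-5-hydroxy-4-methylheptanoate | CCC(O)[C@@H](C)[C@@H](O[Si](C)(C)C(C)(C)C)CC(=O)OC(C)(C)C | intermediate
24 | tert-butyl (3S,4S)-3-(TBS-oxy)-4-methyl-5-oxoheptanoate | CCC(=O)[C@@H](C)[C@@H](O[Si](C)(C)C(C)(C)C)CC(=O)OC(C)(C)C | intermediate
25 | trichlorotitanium (5Z)-enolate of 24 (C5–O–TiCl3, C5=C6; formed in the flask) | C/C=C(\O[Ti](Cl)(Cl)Cl)[C@@H](C)[C@@H](O[Si](C)(C)C(C)(C)C)CC(=O)OC(C)(C)C | intermediate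
26 | tert-butyl (3S,4S,6R,7S,8S)-3-(TBS-oxy)-7-hydroxy-4,6,8-trimethyl-5-oxoundec-10-enoate | C=CC[C@H](C)[C@H](O)[C@@H](C)C(=O)[C@@H](C)[C@@H](O[Si](C)(C)C(C)(C)C)CC(=O)OC(C)(C)C | intermediate
27 | tert-butyl (3S,4S,6R,7S,8S)-3,7-bis(TBS-oxy)-4,6,8-trimethyl-5-oxoundec-10-enoate | C=CC[C@H](C)[C@H](O[Si](C)(C)C(C)(C)C)[C@@H](C)C(=O)[C@@H](C)[C@@H](O[Si](C)(C)C(C)(C)C)CC(=O)OC(C)(C)C | intermediate
28 | tert-butyl (3S,4S,6R,7S,8S)-11-(9-borabicyclo[3.3.1]nonan-9-yl)-3,7-bis(TBS-oxy)-4,6,8-trimethyl-5-oxoundecanoate (formed in the flask) | C1CC2CCCC(C1)B2CCC[C@H](C)[C@H](O[Si](C)(C)C(C)(C)C)[C@@H](C)C(=O)[C@@H](C)[C@@H](O[Si](C)(C)C(C)(C)C)CC(=O)OC(C)(C)C | intermediate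
29 | tert-butyl (3S,4S,6R,7S,8S,12Z,15E,17S)-3,7-bis(TBS-oxy)-17-hydroxy-4,6,8,12,16-pentamethyl-17-(2-methyl-1,3-thiazol-4-yl)-5-oxoheptadeca-12,15-dienoate | Cc1nc(cs1)[C@@H](O)/C(C)=C/C/C=C(/C)CCC[C@H](C)[C@H](O[Si](C)(C)C(C)(C)C)[C@@H](C)C(=O)[C@@H](C)[C@@H](O[Si](C)(C)C(C)(C)C)CC(=O)OC(C)(C)C | intermediate
30 | trimethylsilyl ester and 17-O-trimethylsilyl ether of acid 31 (formed in the flask) | Cc1nc(cs1)[C@@H](O[Si](C)(C)C)/C(C)=C/C/C=C(/C)CCC[C@H](C)[C@H](O[Si](C)(C)C(C)(C)C)[C@@H](C)C(=O)[C@@H](C)[C@@H](O[Si](C)(C)C(C)(C)C)CC(=O)O[Si](C)(C)C | intermediate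
31 | (3S,4S,6R,7S,8S,12Z,15E,17S)-3,7-bis(TBS-oxy)-17-hydroxy-4,6,8,12,16-pentamethyl-17-(2-methyl-1,3-thiazol-4-yl)-5-oxoheptadeca-12,15-dienoic acid | Cc1nc(cs1)[C@@H](O)/C(C)=C/C/C=C(/C)CCC[C@H](C)[C@H](O[Si](C)(C)C(C)(C)C)[C@@H](C)C(=O)[C@@H](C)[C@@H](O[Si](C)(C)C(C)(C)C)CC(=O)O | intermediate
32 | mixed anhydride of acid 31 with 2,4,6-trichlorobenzoic acid (formed in the flask) | Cc1nc(cs1)[C@@H](O)/C(C)=C/C/C=C(/C)CCC[C@H](C)[C@H](O[Si](C)(C)C(C)(C)C)[C@@H](C)C(=O)[C@@H](C)[C@@H](O[Si](C)(C)C(C)(C)C)CC(=O)OC(=O)c1c(Cl)cc(Cl)cc1Cl | intermediate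
33 | (4S,5S,7R,8S,9S,13Z,16E,18S)-4,8-bis(TBS-oxy)-5,7,9,13,17-pentamethyl-18-(2-methyl-1,3-thiazol-4-yl)-1-oxacyclooctadeca-13,16-diene-2,6-dione (18-membered lactone esterified at O17) | Cc1nc(cs1)[C@@H]2/C(C)=C/C/C=C(/C)CCC[C@H](C)[C@H](O[Si](C)(C)C(C)(C)C)[C@@H](C)C(=O)[C@@H](C)[C@@H](O[Si](C)(C)C(C)(C)C)CC(=O)O2 | intermediate
34 | (4S,5S,7R,8S,9S,13Z,16S)-4,8-bis(TBS-oxy)-5,7,9,13-tetramethyl-16-[(1E)-1-(2-methyl-1,3-thiazol-4-yl)prop-1-en-2-yl]-1-oxacyclohexadec-13-ene-2,6-dione (16-membered lactone esterified at O15) | C/C(=C\c1csc(C)n1)[C@@H]1C/C=C(/C)CCC[C@H](C)[C@H](O[Si](C)(C)C(C)(C)C)[C@@H](C)C(=O)[C@@H](C)[C@@H](O[Si](C)(C)C(C)(C)C)CC(=O)O1 | intermediate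
35 | (4S,5S,7R,8S,9S,13Z,16S)-4,8-dihydroxy-5,7,9,13-tetramethyl-16-[(1E)-1-(2-methyl-1,3-thiazol-4-yl)prop-1-en-2-yl]-1-oxacyclohexadec-13-ene-2,6-dione | C/C(=C\c1csc(C)n1)[C@@H]1C/C=C(/C)CCC[C@H](C)[C@H](O)[C@@H](C)C(=O)[C@@H](C)[C@@H](O)CC(=O)O1 | intermediate
36 | (1S,3S,7S,8S,10R,11S,12S,16R)-7,11-dihydroxy-8,10,12,16-tetramethyl-3-[(1E)-1-(2-methyl-1,3-thiazol-4-yl)prop-1-en-2-yl]-4,17-dioxabicyclo[14.1.0]heptadecane-5,9-dione | C/C(=C\c1csc(C)n1)[C@@H]1C[C@@H]2O[C@]2(C)CCC[C@H](C)[C@H](O)[C@@H](C)C(=O)[C@@H](C)[C@@H](O)CC(=O)O1 | target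

**Step count**

Total: 23 steps. Longest linear sequence: 16 steps (16 → 36, steps 8–23).

**Steps most likely to fail**

Step 21 (ring contraction). The palladium may be held by the thiazole nitrogen without engaging the alkene, the tertiary C16–Pd bond may not form, or the ester may ionise and lose the C14 proton. In that case 34 would be made in the conventional order, with the lactone closed directly at O15. This sets out from aldehyde 7 and borane 28 and returns at 34.
- Wittig olefination of 7 with 2-(triphenylphosphoranylidene)propanal (toluene, 90 °C) would give (2E)-2-methyl-3-(2-methyl-1,3-thiazol-4-yl)prop-2-enal F1.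
- Brown allylation (allylB(Ipc)2 made from (−)-Ipc2BOMe and allylmagnesium bromide, Et2O, −100 °C; then NaOH, H2O2) would give (1E,3S)-2-methyl-1-(2-methyl-1,3-thiazol-4-yl)hexa-1,5-dien-3-ol F2.
- TESCl and imidazole would give its triethylsilyl ether F3.
- Cleavage of the terminal alkene (OsO4 cat., NaIO4, 2,6-lutidine, dioxane/water) would give the aldehyde (3S,4E)-4-methyl-5-(2-methyl-1,3-thiazol-4-yl)-3-(TES-oxy)pent-4-enal F4.
- Stork–Zhao olefination with Ph3P=C(I)CH3 (from (1-iodoethyl)triphenylphosphonium iodide and NaN(SiMe3)2, THF, −78 °C) would give the (Z)-vinyl iodide 4-[(1E,3S,5Z)-6-iodo-2-methyl-3-(TES-oxy)hepta-1,5-dien-1-yl]-2-methyl-1,3-thiazole F5.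
- B-alkyl Suzuki coupling of F5 with 28 (PdCl2(dppf), AsPh3, Cs2CO3, DMF/H2O) would give the 15-O-TES tert-butyl ester F6.
- TMSOTf and 2,6-lutidine would turn it into the trimethylsilyl ester F7. HF·pyridine/pyridine in THF at 0 °C would then remove the silyl ester and the allylic triethylsilyl ether to leave the 15-hydroxy acid F8.
- Its mixed anhydride with 2,4,6-trichlorobenzoic acid F9 would close under DMAP at high dilution to 34.

Step 4 (alkenylzinc addition). The thiazolyl aldehyde and its zinc alkoxide can chelate zinc and open a ligand-free pathway, which would erode the enantioselectivity, and hydrozirconation may not fully favour the methyl-bearing carbon. C17 would then be set by resolution. This sets out from 6 and 7 and returns at 10.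
- Hydrozirconation of 6 as before and ZnBr2-catalysed addition of alkenylzirconocene 8 to 7 without chiral ligand would give racemic (2E,5Z)-6-iodo-2-methyl-1-(2-methyl-1,3-thiazol-4-yl)hepta-2,5-dien-1-ol F10.
- A Sharpless kinetic resolution (Ti(OiPr)4, L-(+)-diisopropyl tartrate, t-BuOOH 0.6 equiv, 4 Å sieves, CH2Cl2, −20 °C) would consume the (1R)-enantiomer as the epoxy alcohol (S)-[(2S,3S)-3-[(2Z)-3-iodobut-2-en-1-yl]-2-methyloxiran-2-yl](2-methyl-1,3-thiazol-4-yl)methanol F11 and leave the (1S)-alcohol 10.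

Step 20 (macrolactonisation). Acylation of the hindered, doubly flanked C17 carbinol may be slow, which would favour oligomerisation or β-elimination of the C3 silyloxy group from the activated acid. The order of ester formation and C11–C12 coupling would then be exchanged. This sets out from 27 and 10 and returns at 33.
- TMSOTf and 2,6-lutidine would convert 27 into the trimethylsilyl ester F12, and aqueous work-up would give (3S,4S,6R,7S,8S)-3,7-bis(TBS-oxy)-4,6,8-trimethyl-5-oxoundec-10-enoic acid F13.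
- Bimolecular esterification with 10 (EDC·HCl, DMAP, CH2Cl2) would give the C17 ester F14.
- 9-BBN would hydroborate its terminal alkene to the borane F15.
- Slow addition of F15 to PdCl2(dppf), AsPh3 and Cs2CO3 in DMF/THF/water at high dilution would close the 18-membered ring by intramolecular B-alkyl Suzuki coupling to 33.

**Further compounds**

F1 | step 21 | (2E)-2-methyl-3-(2-methyl-1,3-thiazol-4-yl)prop-2-enal | Cc1nc(cs1)/C=C(\C)C=O
F2 | step 21 | (1E,3S)-2-methyl-1-(2-methyl-1,3-thiazol-4-yl)hexa-1,5-dien-3-ol | Cc1nc(cs1)/C=C(\C)[C@@H](O)CC=C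
F3 | step 21 | 4-[(1E,3S)-2-methyl-3-(TES-oxy)hexa-1,5-dien-1-yl]-2-methyl-1,3-thiazole | Cc1nc(cs1)/C=C(\C)[C@@H](O[Si](CC)(CC)CC)CC=C
F4 | step 21 | (3S,4E)-4-methyl-5-(2-methyl-1,3-thiazol-4-yl)-3-(TES-oxy)pent-4-enal | Cc1nc(cs1)/C=C(\C)[C@@H](O[Si](CC)(CC)CC)CC=O
F5 | step 21 | 4-[(1E,3S,5Z)-6-iodo-2-methyl-3-(TES-oxy)hepta-1,5-dien-1-yl]-2-methyl-1,3-thiazole | Cc1nc(cs1)/C=C(\C)[C@@H](O[Si](CC)(CC)CC)C/C=C(/C)I
F6 | step 21 | tert-butyl (3S,4S,6R,7S,8S,12Z,15S,16E)-3,7-bis(TBS-oxy)-4,6,8,12,16-pentamethyl-17-(2-methyl-1,3-thiazol-4-yl)-5-oxo-15-(TES-oxy)heptadeca-12,16-dienoate | Cc1nc(cs1)/C=C(\C)[C@@H](O[Si](CC)(CC)CC)C/C=C(/C)CCC[C@H](C)[C@H](O[Si](C)(C)C(C)(C)C)[C@@H](C)C(=O)[C@@H](C)[C@@H](O[Si](C)(C)C(C)(C)C)CC(=O)OC(C)(C)C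
F7 | step 21 | trimethylsilyl ester corresponding to F6 | Cc1nc(cs1)/C=C(\C)[C@@H](O[Si](CC)(CC)CC)C/C=C(/C)CCC[C@H](C)[C@H](O[Si](C)(C)C(C)(C)C)[C@@H](C)C(=O)[C@@H](C)[C@@H](O[Si](C)(C)C(C)(C)C)CC(=O)O[Si](C)(C)C
F8 | step 21 | (3S,4S,6R,7S,8S,12Z,15S,16E)-3,7-bis(TBS-oxy)-15-hydroxy-4,6,8,12,16-pentamethyl-17-(2-methyl-1,3-thiazol-4-yl)-5-oxoheptadeca-12,16-dienoic acid | Cc1nc(cs1)/C=C(\C)[C@@H](O)C/C=C(/C)CCC[C@H](C)[C@H](O[Si](C)(C)C(C)(C)C)[C@@H](C)C(=O)[C@@H](C)[C@@H](O[Si](C)(C)C(C)(C)C)CC(=O)O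
F9 | step 21 | mixed anhydride of F8 with 2,4,6-trichlorobenzoic acid | Cc1nc(cs1)/C=C(\C)[C@@H](O)C/C=C(/C)CCC[C@H](C)[C@H](O[Si](C)(C)C(C)(C)C)[C@@H](C)C(=O)[C@@H](C)[C@@H](O[Si](C)(C)C(C)(C)C)CC(=O)OC(=O)c1c(Cl)cc(Cl)cc1Cl
F10 | step 4 | racemic (2E,5Z)-6-iodo-2-methyl-1-(2-methyl-1,3-thiazol-4-yl)hepta-2,5-dien-1-ol | Cc1nc(cs1)C(O)/C(C)=C/C/C=C(/C)I
F11 | step 4 | (S)-[(2S,3S)-3-[(2Z)-3-iodobut-2-en-1-yl]-2-methyloxiran-2-yl](2-methyl-1,3-thiazol-4-yl)methanol | Cc1nc(cs1)[C@H](O)[C@]1(C)O[C@H]1C/C=C(/C)I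
F12 | step 20 | trimethylsilyl (3S,4S,6R,7S,8S)-3,7-bis(TBS-oxy)-4,6,8-trimethyl-5-oxoundec-10-enoate | C=CC[C@H](C)[C@H](O[Si](C)(C)C(C)(C)C)[C@@H](C)C(=O)[C@@H](C)[C@@H](O[Si](C)(C)C(C)(C)C)CC(=O)O[Si](C)(C)C
F13 | step 20 | (3S,4S,6R,7S,8S)-3,7-bis(TBS-oxy)-4,6,8-trimethyl-5-oxoundec-10-enoic acid | C=CC[C@H](C)[C@H](O[Si](C)(C)C(C)(C)C)[C@@H](C)C(=O)[C@@H](C)[C@@H](O[Si](C)(C)C(C)(C)C)CC(=O)O
F14 | step 20 | (1S,2E,5Z)-6-iodo-2-methyl-1-(2-methyl-1,3-thiazol-4-yl)hepta-2,5-dien-1-yl (3S,4S,6R,7S,8S)-3,7-bis(TBS-oxy)-4,6,8-trimethyl-5-oxoundec-10-enoate | C=CC[C@H](C)[C@H](O[Si](C)(C)C(C)(C)C)[C@@H](C)C(=O)[C@@H](C)[C@@H](O[Si](C)(C)C(C)(C)C)CC(=O)O[C@H](c1csc(C)n1)/C(C)=C/C/C=C(/C)I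
F15 | step 20 | 11-(9-borabicyclo[3.3.1]nonan-9-yl) hydroboration product of F14 | C1CC2CCCC(C1)B2CCC[C@H](C)[C@H](O[Si](C)(C)C(C)(C)C)[C@@H](C)C(=O)[C@@H](C)[C@@H](O[Si](C)(C)C(C)(C)C)CC(=O)O[C@H](c1csc(C)n1)/C(C)=C/C/C=C(/C)I
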